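The earlier runs and the new flask are simulated with made-up constants, noise included.

Of the 4 questions, 3 asked what part of the electrophile had reacted at the end of a flask, and the last asked whether free base moved that part.

common to all: electrophile 0.050 M
- Monday's: nucleophile 2.5 equiv; free base 0.80 equiv; run made earlier
- north-east: nucleophile 2.50 equiv; free base 1.70 equiv; time 5.0 min
- south: nucleophile 2.50 equiv; free base 1.30 equiv; time 5.0 min
- east: nucleophile 2.50 equiv; free base 1.00 equiv; time 5.0 min

Monday's run (percent of the electrophile charged)

| time / min | electrophile / % | target / % |
|---|---|---|
| 0.167 | 80.6 | 10.3 |
| 0.417 | 60.1 | 20.8 |
| 0.667 | 45.9 | 28.9 |
| 1.00 | 35.1 | 36.0 |
| 1.50 | 24.7 | 43.8 |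
| 2.00 | 18.8 | 48.3 |
| 2.50 | 15.9 | 51.7 |

(standard deviation of a reading: 0.3 percentage points)

- percentages count the electrophile that a species holds: one idle adduct counts as two
- target is meant together with its idle adduct
- on the list of suspects stand: electrophile + nucleophile -> acid set free + target; nucleophile + acid set free <-> protonated nucleophile; acid set free + free base <-> salt of the base; nucleophile + target -> over-reaction product; electrophile + target <-> idle adduct
- in an amount of target, one idle adduct counts as one target
- what has gone from electrophile into another species counts as reacted, even if it can come back
- no earlier run changes the charge of free base; that part of a forecast is a guess

* part of the electrophile that has reacted at the end, north-east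
* part of the electrophile that has reacted at the end, south
* part of the electrophile that has reacted at the end, east
* what raising the equivalents of free base from its lowest to its highest value here does to the part of the electrophile that has reacted (changes below 5 percentage points count as none) (it falls / no change / it rises)

At Monday's last reading, after 2.50 min, electrophile and target left a gap of 32.4%, against 31.5% after 1.50 min. I read this gap as idle adduct, counted once per adduct, with over-reaction product left out of it; so read, the electrophile held in idle adduct at that reading was more than the free electrophile, and idle adduct was its resting state. The target reading includes those adducts, so free target was 19.3%. From this I took the adduct quotient, the gap divided by the product of c(electrophile) and c(free target), all as fractions of the charge: 10.6.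

I then went to the end by two ways. The first used the electrophile readings. Its last decay constant, 0.440 min⁻¹, carried to 5.0 min, left 5.29%. The second used target: it rose at 0.389 min⁻¹ per unit of free electrophile, a pseudo-first-order constant. With the gap frozen, electrophile times free target stays constant, so the square of free target grows linearly in time. That gave free target 31.1% and electrophile 9.86%.

The two parted, and the first cheated: its constant had already fallen from 1.13 min⁻¹ early on, so holding it still left too little electrophile. The second cheated too: its own balance allowed a gap of 29.5%, less than the gap it had frozen. Putting that gap back through the quotient left 8.97% electrophile, so I committed to 91.0% reacted in north-east, south and east alike. No earlier run changes the free base, so using Monday's rate for every flask, and saying no change, was a guess.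

The forecast gave 92.5%, 92.3% and 92% with no change, and it said of the base: “Extra base therefore has little to do.”

North-east, south and east gave 92.1%, 92.0% and 91.9%, so no change, with 0.19 percentage points from lowest to highest free base.

    electrophile + nucleophile → acid set free + target (k = 5.81 M⁻¹ min⁻¹)
    nucleophile + acid set free ⇌ protonated nucleophile, settled at all times (K = 21000 M⁻¹)
    acid set free + free base ⇌ salt of the base, settled at all times (K = 7200 M⁻¹)
    nucleophile + target → over-reaction product (k = 0.493 M⁻¹ min⁻¹)
    electrophile + target ⇌ idle adduct, settled at all times (K = 210 M⁻¹)

North-east ended with 7.91% electrophile, 60.9% target and 55.3% idle adduct. One more flask, like south but with 0.620 equiv of nucleophile, ended with 42.8% electrophile and 31.4% target. At its charge of 0.050 M, the same as Monday's, the quotient from Monday, with each adduct counted as two as the percentages count it, puts its idle adduct at 51.5%, and that flask held 51.4%.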